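**Plan**
- Numbering as in drimanes: C1 carbinol, C3 chloride, C4 quaternary carbon with the side chain, C5/C10 ring fusion, C8 ester-bearing carbon, C9 formyl-bearing carbon, C11 formyl carbon. Cuts: side-chain C=C and C–CH3, then C3–Cl and C1–O, then C5–C10 together with C8–C9, then C1–C2 (aldol), C5=C6 (olefination) and the two C4–alkyl bonds.
- Enabling feature: ring B is a cyclohexene with the ester on C8 and the formyl-bearing C9 next to the methyl-bearing fusion carbon C10. With C7=C8 moved to C6=C7 it is the adduct of a C9=C10 enal (used as the 1-methoxyallyl cation from its acetal) and a C5=C6–C7=C8–CO2Me dienoate, tethered by C1–C4 of ring A.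
- Forward: the open chain is built linearly; one cationic intramolecular [4+2] step closes ring B (C5–C10, C8–C9) and, through C5–C10, ring A; ring-A oxygen and chlorine and the side chain follow.
- Stereochemistry: C4 comes from ethyl (R)-3-hydroxybutanoate by double Frater–Seebach alkylation. A temporary C1 silyloxy centre (boron aldol) steers the cycloaddition, which sets C5, C9 and C10. C1 is then re-set by α-face epoxidation and SmI2 opening, and C3 by α-face, OH-directed hydrogenation of a vinyl chloride.

Key step: step 8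

Remarks: α is the face opposite the C10 methyl group; C12 is the ester carbon on C8; ring compounds are named as substituted decalins with this numbering. Assumption: aldehyde-acetal 8 (mono-dimethyl acetal of 2-methylfumaraldehyde) and phosphonate 6 are purchased.

Step 1
Reactants: 1 ethyl (3R)-3-hydroxybutanoate
Product: 2 ethyl (2R,3R)-3-hydroxy-2-methylbutanoate
Conditions: LiN(i-Pr)2 (2.2 equiv), THF, −78 to −20 °C; MeI, −78 to 0 °C
Reagents that add atoms: iodomethane, CI
Why: Frater–Seebach alkylation, in which the lithium-chelated dianion of the β-hydroxy ester is methylated on the face opposite the carbinol methyl group and should give the anti (2R,3R) ester.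

Step 2
Reactants: 2 ethyl (2R,3R)-3-hydroxy-2-methylbutanoate
Product: 3 ethyl (2R)-2-[(1R)-1-hydroxyethyl]-2-methylpent-4-enoate
Conditions: LiN(i-Pr)2 (2.2 equiv), THF–DMPU, −78 to −10 °C; allyl bromide
Reagents that add atoms: allyl bromide (3-bromoprop-1-ene), C=CCBr
Why: Second Frater–Seebach alkylation, in which the re-formed chelated dianion again takes the electrophile anti to the carbinol methyl, so allyl enters where methyl entered in step 1 and the quaternary carbon (future C4) should form as one diastereomer.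

Step 3
Reactants: 3 ethyl (2R)-2-[(1R)-1-hydroxyethyl]-2-methylpent-4-enoate
Product: 4 (2S,3R)-2-methyl-2-(prop-2-en-1-yl)butane-1,3-diol
Conditions: LiAlH4, THF, 0 °C to rt
Reagents that add atoms: none
Why: Hydride reduction of the hindered ester to the primary alcohol, with no stereocentre touched.

Step 4
Reactants: 4 (2S,3R)-2-methyl-2-(prop-2-en-1-yl)butane-1,3-diol
Product: 5 (2S)-2-acetyl-2-methylpent-4-enal
Conditions: Dess–Martin periodinane (2.5 equiv), CH2Cl2, rt
Reagents that add atoms: none
Why: Dess–Martin oxidation of both hydroxyl groups, which erases the carbinol centre after it has done its work and leaves a quaternary centre between two carbonyls that cannot epimerize.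

Step 5
Reactants: 5 (2S)-2-acetyl-2-methylpent-4-enal; 6 methyl (2E)-4-(dimethoxyphosphoryl)but-2-enoate (trimethyl 4-phosphonocrotonate)
Product: 7 methyl (2E,4E,6S)-6-acetyl-6-methylnona-2,4,8-trienoate
Conditions: LiN(SiMe3)2, THF, −78 to 0 °C
Reagents that add atoms: none
Why: Vinylogous Horner–Wadsworth–Emmons olefination at the aldehyde, which is far more reactive than the hindered methyl ketone, should give the (2E,4E)-dienoate (future C5=C6–C7=C8–CO2Me).

Step 6
Reactants: 7 methyl (2E,4E,6S)-6-acetyl-6-methylnona-2,4,8-trienoate; 8 (2E)-4,4-dimethoxy-2-methylbut-2-enal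
Product: 9 methyl (2E,4E,6S,9R,10E)-9-hydroxy-12,12-dimethoxy-6,10-dimethyl-7-oxo-6-(prop-2-en-1-yl)dodeca-2,4,10-trienoate
Conditions: (−)-Ipc2BCl, Et3N, Et2O, 0 °C; 8, −78 to −20 °C; H2O2, MeOH, pH 7 buffer
Reagents that add atoms: none
Why: Boron aldol (Paterson type) in which the acetyl methyl is the only enolizable position of 7, its Ipc2B enolate adds 1,2 to enal 8 through a cyclic transition state, and the chiral borane should set the new carbinol (future C1, a temporary control element) as 9R, the antipodal borane being taken if the sense of induction proves opposite.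

Step 7
Reactants: 9 (aldol adduct above)
Product: 10 methyl (2E,4E,6S,9R,10E)-9-(tert-butyldimethylsilyloxy)-12,12-dimethoxy-6,10-dimethyl-7-oxo-6-(prop-2-en-1-yl)dodeca-2,4,10-trienoate
Conditions: t-BuMe2SiCl, imidazole, DMF, rt
Reagents that add atoms: tert-butyldimethylsilyl chloride, CC(C)(C)[Si](C)(C)Cl
Why: Silyl ether formation with the silyl chloride (not a silyl triflate, which would ionize the acetal) protects the β-hydroxy ketone and installs the bulky group that is to sit equatorial in the next step.

Step 8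
Reactants: 10 (silyl ether above)
Product: 12 methyl 1β-(tert-butyldimethylsilyloxy)-9β-(dimethoxymethyl)-4β,10β-dimethyl-3-oxo-4α-(prop-2-enyl)-5α-decal-6-ene-8β-carboxylate (trans-fused), via vinyl oxocarbenium triflate 11 (not isolated)
Conditions: Me3SiOTf (10 mol %), 2,6-di-tert-butyl-4-methylpyridine (20 mol %), CH2Cl2, −78 to −40 °C
Reagents that add atoms: none
Why: Me3SiOTf ionizes the allylic dimethyl acetal of 10 to the 1-methoxyallyl (vinyl oxocarbenium) cation 11, a cationic dienophile with C10 as its electrophilic terminus, which adds across the C5=C6–C7=C8 dienoate in an intramolecular [4+2] cycloaddition forming C5–C10 and C8–C9 before methoxide returns to C11 and regenerates the silyl triflate. The closest known reaction type is the ionic Diels–Alder reaction of α,β-unsaturated acetals, including its intramolecular trienyl-acetal (1,7,9-decatriene) version. Ring B is closed as the cycloaddition ring (C5–C8 of the diene plus C9 and C10), and ring A is closed at the same time as the tether ring through the C5–C10 bond, exo with respect to both π components. The cis relation of the C10 methyl and C11 follows from the E geometry of the dienophile, the trans ring fusion (C10 methyl anti to H5) from the endo position of the oxocarbenium unit with the tether exo, and C8 from the E geometry of the diene terminus. The absolute sense comes from the tether: in the chair-like transition state the C1 silyloxy group lies equatorial and anti to the forming C10–C5 bond, and at C4 the allyl group lies anti while the methyl eclipses C5=C6, so one diene face is used. The step needs endo and π-facial selectivity and selective activation of the dienophile; only the acetal ionizes (ketone and ester stay unactivated) and the low temperature should keep the E geometry of the cation.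

Step 9
Reactants: 12 (cycloadduct above)
Product: 13 methyl 9β-(dimethoxymethyl)-4β,10β-dimethyl-3-oxo-4α-(prop-2-enyl)-5α-decala-1,7-diene-8-carboxylate
Conditions: 1,8-diazabicyclo[5.4.0]undec-7-ene (DBU, 2 equiv), toluene, 80 °C
Reagents that add atoms: none
Why: Base-mediated E1cB loss of the 1-silyloxy group (the ketone can enolize only toward C2) gives the Δ1-3-ketone, and in the same pot deprotonation at C8 with reprotonation at C6 moves the ring-B double bond into conjugation with the ester, while C9 carries an acetal, is not acidic and keeps its configuration.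

Step 10
Reactants: 13 (dienone ester above)
Product: 14 methyl 9β-(dimethoxymethyl)-1α,2α-epoxy-4β,10β-dimethyl-3-oxo-4α-(prop-2-enyl)-5α-decal-7-ene-8-carboxylate
Conditions: 30% H2O2, NaOH (0.3 equiv), MeOH, 0 °C
Reagents that add atoms: hydrogen peroxide, OO
Why: Weitz–Scheffer nucleophilic epoxidation in which hydroperoxide adds to C1 of the enone axially from the α face, away from the axial methyls on C4 and C10, and closes to the 1α,2α-epoxide, the α-substituted enoate being inert.

Step 11
Reactants: 14 (epoxy ketone above)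
Product: 15 methyl 9β-(dimethoxymethyl)-1α-hydroxy-4β,10β-dimethyl-3-oxo-4α-(prop-2-enyl)-5α-decal-7-ene-8-carboxylate
Conditions: SmI2 (2.2 equiv), THF–MeOH, −90 °C
Reagents that add atoms: none
Why: SmI2 reduction of an α,β-epoxy ketone cleaves the C2–O bond through the ketyl and samarium enolate and leaves the axial 1α-hydroxyl with its configuration.

Step 12
Reactants: 15 (β-hydroxy ketone above)
Product: 16 methyl 9β-(dimethoxymethyl)-4β,10β-dimethyl-3-oxo-4α-(prop-2-enyl)-1α-(trimethylsilyloxy)-5α-decal-7-ene-8-carboxylate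
Conditions: Me3SiCl, imidazole, CH2Cl2, 0 °C
Reagents that add atoms: chlorotrimethylsilane, C[Si](C)(C)Cl
Why: Silylation of the hindered axial alcohol under acetal-compatible conditions blocks retro-aldol cleavage, β-elimination and O-sulfonylation in the next step.

Step 13
Reactants: 16 (silyl ether above)
Product: 17 methyl 9β-(dimethoxymethyl)-4β,10β-dimethyl-4α-(prop-2-enyl)-3-(trifluoromethanesulfonyloxy)-1α-(trimethylsilyloxy)-5α-decala-2,7-diene-8-carboxylate
Conditions: KN(SiMe3)2, THF, −78 °C; PhNTf2
Reagents that add atoms: N-phenylbis(trifluoromethanesulfonimide), O=S(=O)(N(c1ccccc1)S(=O)(=O)C(F)(F)F)C(F)(F)F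
Why: The ketone can enolize only toward C2 because C4 is quaternary, and trapping the potassium enolate at −78 °C should give the Δ2 enol triflate faster than β-elimination of the silyloxy group or deprotonation at the less acidic γ-position of the enoate.

Step 14
Reactants: 17 (enol triflate above)
Product: 19 methyl 3-chloro-9β-(dimethoxymethyl)-1α-hydroxy-4β,10β-dimethyl-4α-(prop-2-enyl)-5α-decala-2,7-diene-8-carboxylate, via silyl ether vinyl chloride 18 (not isolated)
Conditions: Ni(OAc)2·4H2O (10 mol %), 1,5-cyclooctadiene, Zn (20 mol %), LiCl, THF–DMA, rt; then K2CO3, MeOH, 0 °C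
Reagents that add atoms: lithium chloride, [Li+].[Cl-]
Why: Nickel-catalysed triflate-to-halide exchange (oxidative addition of the alkenyl triflate to zerovalent nickel, chloride exchange, reductive elimination) gives the vinyl chloride with the double bond fixed at C2=C3, and mild methanolysis then frees the 1α-hydroxyl needed to direct step 16.

Step 15
Reactants: 19 (chloro-diene alcohol above)
Product: 20 methyl 3-chloro-9β-(dimethoxymethyl)-1α-hydroxy-4β,10β-dimethyl-4α-(2-oxoethyl)-5α-decala-2,7-diene-8-carboxylate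
Conditions: OsO4 (2 mol %), NaIO4, 2,6-lutidine, dioxane–H2O, rt
Reagents that add atoms: OsO4, O=[Os](=O)(=O)=O; sodium periodate, [Na+].[O-]I(=O)(=O)=O
Why: Lemieux–Johnson cleavage in which OsO4 dihydroxylates the only unhindered, electron-rich alkene (the terminal allyl group) and periodate cleaves the diol, the chloro-alkene and the enoate being hindered and electron-poor.

Step 16
Reactants: 20 (aldehyde above)
Product: 21 methyl 3β-chloro-9β-(dimethoxymethyl)-1α-hydroxy-4β,10β-dimethyl-4α-(2-oxoethyl)-5α-decal-7-ene-8-carboxylate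
Conditions: [Ir(cod)(PCy3)(py)]PF6 (5 mol %), H2 (1 atm), CH2Cl2, rt
Reagents that add atoms: none
Why: Hydroxyl-directed homogeneous hydrogenation in which the cationic iridium catalyst binds the allylic 1α-hydroxyl and delivers H2 to the α face of C2=C3, also the face remote from the two axial methyls, so that H3 is α and chlorine ends equatorial (3β), the conjugated trisubstituted ester alkene being a poor substrate for this catalyst.

Step 17
Reactants: 21 (saturated chloride above); 22 1-(triphenyl-λ5-phosphanylidene)propan-2-one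
Product: 23 methyl 3β-chloro-9β-(dimethoxymethyl)-1α-hydroxy-4β,10β-dimethyl-4α-[(2E)-4-oxopent-2-enyl]-5α-decal-7-ene-8-carboxylate
Conditions: toluene, 60 °C
Reagents that add atoms: none
Why: Wittig olefination with the stabilized acetonyl ylide should give the (E)-enone at the unhindered aldehyde and tolerates the free hydroxyl, the chloride, the ester and the acetal.

Step 18
Reactants: 23 (enone above)
Product: 24 methyl 3β-chloro-9β-(dimethoxymethyl)-1α-hydroxy-4α-[(2E)-4-hydroxy-4-methylpent-2-enyl]-4β,10β-dimethyl-5α-decal-7-ene-8-carboxylate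
Conditions: MeMgBr (3 equiv), CeCl3, THF, −78 °C
Reagents that add atoms: methylmagnesium bromide, C[Mg]Br
Why: Cerium-mediated 1,2-addition of the methyl Grignard reagent to the enone carbonyl (after deprotonation of the 1-hydroxyl) gives the tertiary allylic alcohol, the hindered conjugated methyl ester reacting much more slowly at −78 °C.

Step 19
Reactants: 24 (acetal above)
Product: 25 target, methyl 3β-chloro-9β-formyl-1α-hydroxy-4α-[(2E)-4-hydroxy-4-methylpent-2-enyl]-4β,10β-dimethyl-5α-decal-7-ene-8-carboxylate (CNP0167913.1)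
Conditions: pyridinium p-toluenesulfonate (cat.), acetone–H2O, 40 °C
Reagents that add atoms: water, O
Why: Mild acid-catalysed acetal hydrolysis releases the C9 formyl group without base, so the 9β configuration set in step 8 and the acid-sensitive tertiary allylic alcohol should survive.

**Compound list**
1 | ethyl (3R)-3-hydroxybutanoate | C[C@@H](O)CC(=O)OCC | starting material
2 | ethyl (2R,3R)-3-hydroxy-2-methylbutanoate | C[C@@H](O)[C@@H](C)C(=O)OCC | intermediate
3 | ethyl (2R)-2-[(1R)-1-hydroxyethyl]-2-methylpent-4-enoate | C[C@@H](O)[C@@](C)(CC=C)C(=O)OCC | intermediate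
4 | (2S,3R)-2-methyl-2-(prop-2-en-1-yl)butane-1,3-diol | C[C@@H](O)[C@@](C)(CC=C)CO | intermediate
5 | (2S)-2-acetyl-2-methylpent-4-enal | CC(=O)[C@@](C)(CC=C)C=O | intermediate
6 | methyl (2E)-4-(dimethoxyphosphoryl)but-2-enoate | COC(=O)/C=C/CP(=O)(OC)OC | starting material
7 | methyl (2E,4E,6S)-6-acetyl-6-methylnona-2,4,8-trienoate | COC(=O)/C=C/C=C/[C@](C)(CC=C)C(C)=O | intermediate
8 | (2E)-4,4-dimethoxy-2-methylbut-2-enal | O=C/C(C)=C/C(OC)OC | starting material
9 | methyl (2E,4E,6S,9R,10E)-9-hydroxy-12,12-dimethoxy-6,10-dimethyl-7-oxo-6-(prop-2-en-1-yl)dodeca-2,4,10-trienoate | COC(=O)/C=C/C=C/[C@](C)(CC=C)C(=O)C[C@@H](O)/C(C)=C/C(OC)OC | intermediate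
10 | methyl (2E,4E,6S,9R,10E)-9-(tert-butyldimethylsilyloxy)-12,12-dimethoxy-6,10-dimethyl-7-oxo-6-(prop-2-en-1-yl)dodeca-2,4,10-trienoate | COC(=O)/C=C/C=C/[C@](C)(CC=C)C(=O)C[C@@H](O[Si](C)(C)C(C)(C)C)/C(C)=C/C(OC)OC | intermediate
11 | vinyl oxocarbenium triflate (10 after loss of one methoxide from C12 of the chain; 1-methoxyallyl cation) | COC(=O)/C=C/C=C/[C@](C)(CC=C)C(=O)C[C@@H](O[Si](C)(C)C(C)(C)C)/C(C)=C/C=[O+]/C.[O-]S(=O)(=O)C(F)(F)F | intermediate
12 | methyl 1β-(tert-butyldimethylsilyloxy)-9β-(dimethoxymethyl)-4β,10β-dimethyl-3-oxo-4α-(prop-2-enyl)-5α-decal-6-ene-8β-carboxylate | COC(=O)[C@H]1C=C[C@H]2[C@](C)(CC=C)C(=O)C[C@@H](O[Si](C)(C)C(C)(C)C)[C@]2(C)[C@H]1C(OC)OC | intermediate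
13 | methyl 9β-(dimethoxymethyl)-4β,10β-dimethyl-3-oxo-4α-(prop-2-enyl)-5α-decala-1,7-diene-8-carboxylate | COC(=O)C1=CC[C@H]2[C@](C)(CC=C)C(=O)C=C[C@]2(C)[C@H]1C(OC)OC | intermediate
14 | methyl 9β-(dimethoxymethyl)-1α,2α-epoxy-4β,10β-dimethyl-3-oxo-4α-(prop-2-enyl)-5α-decal-7-ene-8-carboxylate | COC(=O)C1=CC[C@H]2[C@](C)(CC=C)C(=O)[C@@H]3O[C@@H]3[C@]2(C)[C@H]1C(OC)OC | intermediate
15 | methyl 9β-(dimethoxymethyl)-1α-hydroxy-4β,10β-dimethyl-3-oxo-4α-(prop-2-enyl)-5α-decal-7-ene-8-carboxylate | COC(=O)C1=CC[C@H]2[C@](C)(CC=C)C(=O)C[C@H](O)[C@]2(C)[C@H]1C(OC)OC | intermediate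
16 | methyl 9β-(dimethoxymethyl)-4β,10β-dimethyl-3-oxo-4α-(prop-2-enyl)-1α-(trimethylsilyloxy)-5α-decal-7-ene-8-carboxylate | COC(=O)C1=CC[C@H]2[C@](C)(CC=C)C(=O)C[C@H](O[Si](C)(C)C)[C@]2(C)[C@H]1C(OC)OC | intermediate
17 | methyl 9β-(dimethoxymethyl)-4β,10β-dimethyl-4α-(prop-2-enyl)-3-(trifluoromethanesulfonyloxy)-1α-(trimethylsilyloxy)-5α-decala-2,7-diene-8-carboxylate | COC(=O)C1=CC[C@H]2[C@](C)(CC=C)C(OS(=O)(=O)C(F)(F)F)=C[C@H](O[Si](C)(C)C)[C@]2(C)[C@H]1C(OC)OC | intermediate
18 | methyl 3-chloro-9β-(dimethoxymethyl)-4β,10β-dimethyl-4α-(prop-2-enyl)-1α-(trimethylsilyloxy)-5α-decala-2,7-diene-8-carboxylate | COC(=O)C1=CC[C@H]2[C@](C)(CC=C)C(Cl)=C[C@H](O[Si](C)(C)C)[C@]2(C)[C@H]1C(OC)OC | intermediate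
19 | methyl 3-chloro-9β-(dimethoxymethyl)-1α-hydroxy-4β,10β-dimethyl-4α-(prop-2-enyl)-5α-decala-2,7-diene-8-carboxylate | COC(=O)C1=CC[C@H]2[C@](C)(CC=C)C(Cl)=C[C@H](O)[C@]2(C)[C@H]1C(OC)OC | intermediate
20 | methyl 3-chloro-9β-(dimethoxymethyl)-1α-hydroxy-4β,10β-dimethyl-4α-(2-oxoethyl)-5α-decala-2,7-diene-8-carboxylate | COC(=O)C1=CC[C@H]2[C@](C)(CC=O)C(Cl)=C[C@H](O)[C@]2(C)[C@H]1C(OC)OC | intermediate
21 | methyl 3β-chloro-9β-(dimethoxymethyl)-1α-hydroxy-4β,10β-dimethyl-4α-(2-oxoethyl)-5α-decal-7-ene-8-carboxylate | COC(=O)C1=CC[C@H]2[C@](C)(CC=O)[C@@H](Cl)C[C@H](O)[C@]2(C)[C@H]1C(OC)OC | intermediate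
22 | 1-(triphenyl-λ5-phosphanylidene)propan-2-one | CC(=O)C=P(c1ccccc1)(c1ccccc1)c1ccccc1 | starting material
23 | methyl 3β-chloro-9β-(dimethoxymethyl)-1α-hydroxy-4β,10β-dimethyl-4α-[(2E)-4-oxopent-2-enyl]-5α-decal-7-ene-8-carboxylate | COC(=O)C1=CC[C@H]2[C@](C)(C/C=C/C(C)=O)[C@@H](Cl)C[C@H](O)[C@]2(C)[C@H]1C(OC)OC | intermediate
24 | methyl 3β-chloro-9β-(dimethoxymethyl)-1α-hydroxy-4α-[(2E)-4-hydroxy-4-methylpent-2-enyl]-4β,10β-dimethyl-5α-decal-7-ene-8-carboxylate | COC(=O)C1=CC[C@H]2[C@](C)(C/C=C/C(C)(C)O)[C@@H](Cl)C[C@H](O)[C@]2(C)[C@H]1C(OC)OC | intermediate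
25 | methyl 3β-chloro-9β-formyl-1α-hydroxy-4α-[(2E)-4-hydroxy-4-methylpent-2-enyl]-4β,10β-dimethyl-5α-decal-7-ene-8-carboxylate (CNP0167913.1) | COC(=O)C1=CC[C@H]2[C@](C)(C/C=C/C(C)(C)O)[C@@H](Cl)C[C@H](O)[C@]2(C)[C@H]1C=O | target

Total step count: 19. Longest linear sequence: 19 steps (from 1).

**Steps most likely to fail**

Step 8. The cation may rotate about C9–C10 and lose its E geometry, may ionize at C1 with loss of the silyloxy group, or may be captured too slowly by the electron-poor diene, which would weaken endo and π-facial control. The fallback replaces the cationic dienophile by the neutral enal. It sets out from 10, whose acetal is hydrolysed (oxalic acid on wet silica gel, CH2Cl2) to methyl (2E,4E,6S,9R,10E)-9-(tert-butyldimethylsilyloxy)-6,10-dimethyl-7,12-dioxo-6-(prop-2-en-1-yl)dodeca-2,4,10-trienoate F1. This is cyclized in a Lewis-acid-promoted intramolecular Diels–Alder reaction (Me2AlCl, CH2Cl2, −40 °C to rt; thermal alternative toluene, 150 °C) to methyl 1β-(tert-butyldimethylsilyloxy)-9β-formyl-4β,10β-dimethyl-3-oxo-4α-(prop-2-enyl)-5α-decal-6-ene-8β-carboxylate F2. Acetalization (HC(OMe)3, pyridinium p-toluenesulfonate, MeOH) comes back to the route at 12.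

Step 16. Hydrogenolysis of the C–Cl bond (β-chloride elimination from an alkyliridium intermediate) or reduction of the C7=C8 enoate may compete. The fallback is a radical hydrogenation by hydrogen-atom transfer, which has no carbon–metal bond. It sets out from 20 with Mn(dpm)3 (dpm = dipivaloylmethanate, cat.), PhSiH3 and t-BuOOH in i-PrOH at rt. H• adds to C2 and the α-chloro radical at C3 should take the second hydrogen axially from the α face, giving the equatorial chloride. It comes back at 21 and makes no new compound. Its own weak point is that the conjugated ester can also accept a hydrogen atom.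

Step 14. Oxidative addition may be slow at the triflate flanked by the quaternary C4, or the triflate may be reduced to the alkene. The fallback goes through an organotin compound. It sets out from 17, which is stannylated (Pd(PPh3)4, (Me3Sn)2, LiCl, dioxane, 90 °C) to methyl 9β-(dimethoxymethyl)-4β,10β-dimethyl-4α-(prop-2-enyl)-1α-(trimethylsilyloxy)-3-(trimethylstannyl)-5α-decala-2,7-diene-8-carboxylate F3. Chlorodestannylation with CuCl2 in THF comes back to the route at 18, which is desilylated as in step 14.

Further compounds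
F1 | step 8 | methyl (2E,4E,6S,9R,10E)-9-(tert-butyldimethylsilyloxy)-6,10-dimethyl-7,12-dioxo-6-(prop-2-en-1-yl)dodeca-2,4,10-trienoate | COC(=O)/C=C/C=C/[C@](C)(CC=C)C(=O)C[C@@H](O[Si](C)(C)C(C)(C)C)/C(C)=C/C=O
F2 | step 8 | methyl 1β-(tert-butyldimethylsilyloxy)-9β-formyl-4β,10β-dimethyl-3-oxo-4α-(prop-2-enyl)-5α-decal-6-ene-8β-carboxylate | COC(=O)[C@H]1C=C[C@H]2[C@](C)(CC=C)C(=O)C[C@@H](O[Si](C)(C)C(C)(C)C)[C@]2(C)[C@H]1C=O
F0 | step 16 | none | none
F3 | step 14 | methyl 9β-(dimethoxymethyl)-4β,10β-dimethyl-4α-(prop-2-enyl)-1α-(trimethylsilyloxy)-3-(trimethylstannyl)-5α-decala-2,7-diene-8-carboxylate | COC(=O)C1=CC[C@H]2[C@](C)(CC=C)C([Sn](C)(C)C)=C[C@H](O[Si](C)(C)C)[C@]2(C)[C@H]1C(OC)OC
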